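**Retrosynthetic overview**

Numbering (germacranolide): ring C1–C10 (C1=C10 with CO2Me on C10, C4–C5 oxirane, C6 lactone oxygen, C7 ring fusion, C8 methacrylate, C9 acetate); lactone C11(=C13H2)–C12(=O)–O6.
Late disconnections: the 4,5-epoxide (peripheral mCPBA), the C9 acetate and the C8 methacrylate, leading back to a macrocyclic hydroxy α-methylene lactone.
Key disconnection C7–C11: PMe3 isomerises an acrylate on O6 into the lactone. O6 sits on the carbon next to C7, so the acrylate α-carbon C11 reaches the backside of the C7–O bond of a cis-7,8-epoxide (5-exo), and the epoxide oxygen becomes the free C8 hydroxyl.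
The ten-membered ring comes from RCM at C1=C10 (Morita–Baylis–Hillman acrylate + terminal alkene) after a Nozaki–Hiyama–Kishi union at C5–C6; ring order: 7,8-oxirane, ten-membered carbocycle, lactone, 4,5-oxirane.
Stereocontrol: only C9 is set by catalysis (asymmetric MBH); C7/C8 (directed epoxidation), C6 (Felkin addition), C7 again (SN2 inversion in the key step) and C4/C5 are relayed from it.

Key step: step 13

Remark: CIP descriptors at C6–C9 change along the route only because substituent priorities change; no stereocentre other than C7 (step 13) is inverted, and the SMILES are authoritative.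

**Route**

Step 1
Reactants: 1 1-methoxy-4-[(prop-2-yn-1-yloxy)methyl]benzene (PMB propargyl ether)
Product: 3 4-[(4-methoxybenzyl)oxy]but-2-ynal, via lithium acetylide 2 (not isolated)
Conditions: n-BuLi, THF, −78 °C; DMF, −78 → 0 °C; inverse quench into cold aq KH2PO4
Reagents that add atoms: N,N-dimethylformamide CN(C)C=O
Why: Formylation of a lithium acetylide with DMF, with an inverse phosphate quench so that the liberated amine cannot add to the ynal; no stereocentre is formed.

Step 2
Reactants: 3 4-[(4-methoxybenzyl)oxy]but-2-ynal; 4 1,1,1,3,3,3-hexafluoropropan-2-yl prop-2-enoate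
Product: 5 1,1,1,3,3,3-hexafluoropropan-2-yl 2-[(1S)-1-hydroxy-4-[(4-methoxybenzyl)oxy]but-2-yn-1-yl]prop-2-enoate
Conditions: α-isocupreine (quinine-derived pseudoenantiomer of β-isocupreidine, 10 mol %), DMF, −55 °C
Reagents that add atoms: none
Why: Catalytic asymmetric Morita–Baylis–Hillman reaction in which the quinuclidine nitrogen adds to the activated acrylate and the phenolic OH of the catalyst hydrogen-bonds the aldehyde, so the enolate attacks one carbonyl face and C9 should form as the (S)-carbinol (β-isocupreidine gives the R series, its pseudoenantiomer the S series).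

Step 3
Reactants: 5 hexafluoroisopropyl ester MBH adduct
Product: 6 methyl 2-[(1S)-1-hydroxy-4-[(4-methoxybenzyl)oxy]but-2-yn-1-yl]prop-2-enoate
Conditions: MeOH, Et3N (cat.), 0 °C → rt
Reagents that add atoms: methanol CO
Why: Base-catalysed transesterification of the activated fluoroalkyl ester to the methyl ester, which leaves the carbinol untouched.

Step 4
Reactants: 6 methyl ester MBH adduct
Product: 7 methyl 2-[(1S,2Z)-1-hydroxy-4-[(4-methoxybenzyl)oxy]but-2-en-1-yl]prop-2-enoate
Conditions: H2 (1 atm), Lindlar catalyst (Pd/CaCO3 poisoned with Pb(OAc)2), quinoline, EtOAc, rt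
Reagents that add atoms: none
Why: Lindlar semihydrogenation delivers H2 syn to the alkyne and should give the Z-alkene while sparing the conjugated 1,1-disubstituted alkene and the benzylic ether.

Step 5
Reactants: 7 (Z)-allylic alcohol
Product: 8 methyl 2-[(R)-hydroxy{(2S,3R)-3-[[(4-methoxybenzyl)oxy]methyl]oxiran-2-yl}methyl]prop-2-enoate (cis-epoxide, threo to the C9 hydroxyl)
Conditions: mCPBA, Na2HPO4 (solid), CH2Cl2, 0 °C → rt
Reagents that add atoms: 3-chloroperoxybenzoic acid OOC(=O)c1cccc(Cl)c1
Why: Henbest hydroxyl-directed epoxidation, in which allylic 1,3-strain with the cis CH2OPMB group holds C9–H in the alkene plane and the peracid hydrogen-bonded to O9 adds to the face carrying the hydroxyl, so the threo cis-epoxy alcohol should form (C7 and C8 relayed from C9) while the electron-poor acrylate stays inert.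

Step 6
Reactants: 8 threo cis-epoxy alcohol
Product: 9 C9 tert-butyldimethylsilyl ether of 8 (configuration unchanged)
Conditions: TBSCl, imidazole, DMF, rt
Reagents that add atoms: tert-butyldimethylsilyl chloride CC(C)(C)[Si](C)(C)Cl
Why: Silylation of the secondary alcohol, which blocks O9 until the end of the route.

Step 7
Reactants: 9 silyl ether
Product: 10 primary C6 alcohol, methyl 2-{[(tert-butyldimethylsilyl)oxy][3-(hydroxymethyl)oxiran-2-yl]methyl}prop-2-enoate (configuration as in 8)
Conditions: DDQ, CH2Cl2/pH 7 phosphate buffer, 0 °C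
Reagents that add atoms: none
Why: Oxidative cleavage of the PMB ether by DDQ through the benzylic oxocarbenium ion, to which the silyl ether, the epoxide and the acrylate are inert.

Step 8
Reactants: 10 primary epoxy alcohol
Product: 11 cis-epoxy aldehyde, methyl 2-{[(tert-butyldimethylsilyl)oxy](3-formyloxiran-2-yl)methyl}prop-2-enoate (configuration as in 8)
Conditions: Dess–Martin periodinane, NaHCO3, CH2Cl2, 0 °C → rt; used crude
Reagents that add atoms: none
Why: Dess–Martin oxidation under buffered conditions should give the cis-epoxy aldehyde without epimerisation at C7.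

Step 9
Reactants: 12 hex-1-en-5-yne
Product: 14 (1E)-1-iodo-2-methylhexa-1,5-diene, via alkenylalane 13 (not isolated)
Conditions: AlMe3, Cp2ZrCl2 (0.25 equiv), CH2Cl2, 0 °C → rt; then I2, THF, −30 → 0 °C
Reagents that add atoms: trimethylaluminium C[Al](C)C; iodine II
Why: Zirconium-catalysed Negishi carboalumination adds Me–Al syn across the terminal alkyne with methyl on the internal carbon, and iodinolysis with retention gives the E vinyl iodide, the monosubstituted alkene reacting much more slowly.

Step 10
Reactants: 11 cis-epoxy aldehyde; 14 (1E)-1-iodo-2-methylhexa-1,5-diene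
Product: 15 methyl 2-{[(tert-butyldimethylsilyl)oxy]{3-[(1R,2E)-1-hydroxy-3-methylhepta-2,6-dien-1-yl]oxiran-2-yl}methyl}prop-2-enoate (C6 alcohol erythro to the cis-epoxide)
Conditions: CrCl2 (excess), NiCl2 (2 mol %), DMSO, rt
Reagents that add atoms: none
Why: Nozaki–Hiyama–Kishi alkenylation is chemoselective for the aldehyde in the presence of both esters and keeps the alkene geometry, and Felkin–Anh attack anti to the epoxide C–O bond should give the erythro carbinol at C6.

Step 11
Reactants: 15 acyclic epoxy alcohol
Product: 16 macrocyclic epoxy alcohol, methyl 9-[(tert-butyldimethylsilyl)oxy]-7,8-epoxy-6-hydroxy-4-methylcyclodeca-1(10),4-diene-10-carboxylate (target numbering; ring-cis C1=C10, 4E, cis-epoxide)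
Conditions: second-generation Hoveyda–Grubbs catalyst (H2IMes)Cl2Ru=CH(2-i-PrOC6H4) (15 mol %), 1,4-benzoquinone, toluene (0.5 mM), 90 °C, Ar sparge
Reagents that add atoms: none
Why: Ring-closing metathesis in which the catalyst loads on the monosubstituted alkene and closes onto the 1,1-disubstituted acrylate, the cis-epoxide serving as a turn element, so the trisubstituted enoate should form with the less strained ring-cis geometry (CO2Me trans to C2) as ethene is lost.

Step 12
Reactants: 16 macrocyclic epoxy alcohol
Product: 17 C6 acrylate of 16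
Conditions: acryloyl chloride, i-Pr2NEt, CH2Cl2, −30 → 0 °C
Reagents that add atoms: acryloyl chloride C=CC(=O)Cl
Why: O-Acylation of the secondary allylic alcohol with an acid chloride under mild base, which touches no stereocentre.

Step 13
Reactants: 17 macrocyclic epoxy acrylate
Product: 18 macrocyclic α-methylene-γ-butyrolactone (6,12-olide) with free C8 hydroxyl, C9 silyl ether and 4E-alkene (C6–C9 configured as in the target)
Conditions: PMe3 (1.0 equiv, 1 M in THF), t-BuOH/THF (4:1), 5 mM, rt → 45 °C
Reagents that add atoms: none
Why: Proposed new method: PMe3 adds reversibly to the unhindered acrylate terminus (C13) to give a β-phosphonium ester enolate whose α-carbon C11 attacks C7 of the cis-epoxide from the face opposite the epoxide oxygen, the resulting C8 alkoxide takes the now acidic C11 proton through a six-membered transfer assisted by t-BuOH, and E1cB loss of PMe3 unveils the exocyclic methylene, so the step is a net isomerisation. The closest known reaction type is the trialkylphosphine-mediated intramolecular Morita–Baylis–Hillman-type α-alkylation of enones by tethered alkyl halides and epoxides, here extended to an acrylate ester with an ester tether. The lactone ring closes in the 5-exo-tet mode, preferred over 6-endo attack at C8 by ring size and by the greater hindrance at C8 next to the silyloxy-bearing C9. C7 is the only new stereocentre and is set by stereospecific SN2 inversion, so it is dictated by the epoxide configuration (itself relayed from C9), and the erythro relationship between O6 and the epoxide guarantees the trans ring fusion. The step needs chemoselectivity for the acrylate over the ring enoate (trisubstituted and β-branched, hence inert to phosphine addition), backside access to C7 (available when the C5–C6–C7–C8 ring torsion is near anti, which places O6 antiperiplanar to the breaking C7–O bond and is also the torsion of the product), and suppression of intermolecular Rauhut–Currier oligomerisation (high dilution). The protic medium activates the epoxide by hydrogen bonding and protonates the alkoxide before silyl migration or attack on the C14 ester can compete.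

Step 14
Reactants: 18 macrocyclic hydroxy lactone
Product: 19 C8 methacrylate of 18
Conditions: methacrylic anhydride, Et3N, DMAP (cat.), CH2Cl2, 0 °C
Reagents that add atoms: methacrylic anhydride C=C(C)C(=O)OC(=O)C(C)=C
Why: DMAP-catalysed acylation of the C8 alcohol, carried out directly on the freshly formed alcohol so that it cannot lactonise onto the C14 ester.

Step 15
Reactants: 19 methacrylate silyl ether
Product: 20 C9 alcohol (desilylated 19)
Conditions: HF·pyridine, pyridine, THF, 0 °C → rt
Reagents that add atoms: none
Why: Fluoride-mediated desilylation under buffered acidic conditions, which avoids the alkoxide that would allow acyl migration from O8 to O9.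

Step 16
Reactants: 20 C9 alcohol
Product: 21 C9 acetate (the 4,5-alkene precursor of the target)
Conditions: Ac2O, pyridine, DMAP (cat.), CH2Cl2, 0 °C
Reagents that add atoms: acetic anhydride CC(=O)OC(C)=O
Why: Standard acetylation of the secondary allylic alcohol under non-alkoxide conditions that should not scramble the neighbouring methacrylate.

Step 17
Reactants: 21 diester diene lactone
Product: 22 target, the (4R,5R)-4,5-epoxide of 21
Conditions: mCPBA, NaHCO3, CH2Cl2, 0 °C
Reagents that add atoms: 3-chloroperoxybenzoic acid OOC(=O)c1cccc(Cl)c1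
Why: Prilezhaev epoxidation of the only electron-rich alkene (the three others are conjugated to carbonyl groups), where attack on the exposed peripheral face of the E-alkene held roughly perpendicular to the ten-membered ring, as in related 4,5-epoxygermacranolides, should give the (4R,5R) epoxide.

**Compound list**

1 | 1-methoxy-4-[(prop-2-yn-1-yloxy)methyl]benzene | C#CCOCc1ccc(OC)cc1 | starting material
2 | {3-[(4-methoxybenzyl)oxy]prop-1-yn-1-yl}lithium | [Li]C#CCOCc1ccc(OC)cc1 | intermediate
3 | 4-[(4-methoxybenzyl)oxy]but-2-ynal | O=CC#CCOCc1ccc(OC)cc1 | intermediate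
4 | 1,1,1,3,3,3-hexafluoropropan-2-yl prop-2-enoate | C=CC(=O)OC(C(F)(F)F)C(F)(F)F | starting material
5 | 1,1,1,3,3,3-hexafluoropropan-2-yl 2-[(1S)-1-hydroxy-4-[(4-methoxybenzyl)oxy]but-2-yn-1-yl]prop-2-enoate | C=C([C@@H](O)C#CCOCc1ccc(OC)cc1)C(=O)OC(C(F)(F)F)C(F)(F)F | intermediate
6 | methyl 2-[(1S)-1-hydroxy-4-[(4-methoxybenzyl)oxy]but-2-yn-1-yl]prop-2-enoate | C=C([C@@H](O)C#CCOCc1ccc(OC)cc1)C(=O)OC | intermediate
7 | methyl 2-[(1S,2Z)-1-hydroxy-4-[(4-methoxybenzyl)oxy]but-2-en-1-yl]prop-2-enoate | C=C([C@@H](O)/C=C\COCc1ccc(OC)cc1)C(=O)OC | intermediate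
8 | methyl 2-[(R)-hydroxy{(2S,3R)-3-[[(4-methoxybenzyl)oxy]methyl]oxiran-2-yl}methyl]prop-2-enoate | C=C([C@@H](O)[C@@H]1O[C@@H]1COCc1ccc(OC)cc1)C(=O)OC | intermediate
9 | C9 tert-butyldimethylsilyl ether of 8 | C=C([C@@H](O[Si](C)(C)C(C)(C)C)[C@@H]1O[C@@H]1COCc1ccc(OC)cc1)C(=O)OC | intermediate
10 | methyl 2-{[(tert-butyldimethylsilyl)oxy][3-(hydroxymethyl)oxiran-2-yl]methyl}prop-2-enoate (cis-epoxide, configuration as in 8) | C=C([C@@H](O[Si](C)(C)C(C)(C)C)[C@@H]1O[C@@H]1CO)C(=O)OC | intermediate
11 | methyl 2-{[(tert-butyldimethylsilyl)oxy](3-formyloxiran-2-yl)methyl}prop-2-enoate (cis-epoxy aldehyde, configuration as in 8) | C=C([C@@H](O[Si](C)(C)C(C)(C)C)[C@@H]1O[C@@H]1C=O)C(=O)OC | intermediate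
12 | hex-1-en-5-yne | C=CCCC#C | starting material
13 | dimethyl[(1E)-2-methylhexa-1,5-dien-1-yl]alumane | C=CCC/C(C)=C/[Al](C)C | intermediate
14 | (1E)-1-iodo-2-methylhexa-1,5-diene | C=CCC/C(C)=C/I | intermediate
15 | methyl 2-{[(tert-butyldimethylsilyl)oxy]{3-[(1R,2E)-1-hydroxy-3-methylhepta-2,6-dien-1-yl]oxiran-2-yl}methyl}prop-2-enoate (cis-epoxide; C6 alcohol erythro, C9 silyl ether threo to it) | C=CCC/C(C)=C/[C@@H](O)[C@H]1O[C@H]1[C@H](O[Si](C)(C)C(C)(C)C)C(=C)C(=O)OC | intermediate
16 | methyl 9-[(tert-butyldimethylsilyl)oxy]-7,8-epoxy-6-hydroxy-4-methylcyclodeca-1(10),4-diene-10-carboxylate (target numbering; ring-cis C1=C10, 4E, cis-epoxide) | COC(=O)/C1=C/CC/C(C)=C/[C@@H](O)[C@H]2O[C@H]2[C@@H]1O[Si](C)(C)C(C)(C)C | intermediate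
17 | C6 acrylate of 16 | COC(=O)/C1=C/CC/C(C)=C/[C@@H](OC(=O)C=C)[C@H]2O[C@H]2[C@@H]1O[Si](C)(C)C(C)(C)C | intermediate
18 | macrocyclic trans-fused α-methylene-γ-butyrolactone with free C8 hydroxyl, C9 silyl ether and 4E-alkene | O[C@@H]1[C@H]2C(=C)C(=O)O[C@@H]2/C=C(C)/CC/C=C(/C(=O)OC)[C@H]1O[Si](C)(C)C(C)(C)C | intermediate
19 | C8 methacrylate of 18 | C=C(C)C(=O)O[C@@H]1[C@H]2C(=C)C(=O)O[C@@H]2/C=C(C)/CC/C=C(/C(=O)OC)[C@H]1O[Si](C)(C)C(C)(C)C | intermediate
20 | C9 alcohol (desilylated 19) | C=C(C)C(=O)O[C@@H]1[C@H]2C(=C)C(=O)O[C@@H]2/C=C(C)/CC/C=C(/C(=O)OC)[C@H]1O | intermediate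
21 | C9 acetate of 20 (4,5-alkene precursor of the target) | C=C(C)C(=O)O[C@@H]1[C@H]2C(=C)C(=O)O[C@@H]2/C=C(C)/CC/C=C(/C(=O)OC)[C@H]1OC(C)=O | intermediate
22 | CNP0153978.7, the (4R,5R,6S,7R,8R,9R)-configured 9-acetoxy-4,5-epoxy-8-methacryloyloxy melampolide methyl ester | C=C(C)C(=O)O[C@@H]1[C@H]2C(=C)C(=O)O[C@@H]2[C@H]2O[C@]2(C)CC/C=C(/C(=O)OC)[C@H]1OC(C)=O | target

**Summary**

Total step count: 17. Longest linear sequence: 16 steps (steps 1–8 and 10–17); step 9 is a one-step branch.

Steps most likely to fail:

Step 13 (proposed new method). The phosphonium enolate of an acrylate ester may form too sparingly, or the ester may reach its cyclisation-competent rotamer too slowly, so that intermolecular Rauhut–Currier oligomerisation or direct phosphine attack on the epoxide wins. The fallback uses known stoichiometric carbanion chemistry and sets out from 16. Esterification with diethylphosphonoacetic acid (DCC, DMAP, CH2Cl2) would give the C6 diethylphosphonoacetate F1. Deprotonation (LiN(SiMe3)2, THF, −78 → 0 °C, kept cold to avoid phosphoryl transfer to the new alkoxide) lets the phosphonate-stabilised carbanion open the epoxide at C7 in the same 5-exo-tet sense with inversion, giving the macrocyclic α-(diethoxyphosphoryl) lactone F2 as a mixture of C11 epimers. Horner–Wadsworth–Emmons methylenation with aqueous formaldehyde and K2CO3 then comes back to the route at 18.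

Step 11. Intermolecular metathesis (oligomerisation) may outpace closure of the ten-membered ring onto the hindered, electron-poor 1,1-disubstituted alkene. The fallback reverses the order of ring formation and sets out from 15. Acryloylation (acryloyl chloride, i-Pr2NEt) would give the C6 acrylate of the acyclic epoxy alcohol F3. The phosphine-mediated cyclisation of step 13, now on a conformationally free chain, would give the acyclic trans-disubstituted α-methylene-γ-butyrolactone F4 with its free C8 hydroxyl. Ring-closing metathesis of F4 on this rigid lactone template (closure onto the lactone methylene would need an eight-membered ring containing the E-alkene and is not expected) comes back to the route at 18, bypassing 16 and 17.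

Step 17. Facial selectivity may be poor if the ten-membered ring populates a conformer that exposes the other face of C4=C5. The fallback replaces substrate control by reagent control and sets out from 21: Shi epoxidation with the D-fructose-derived ketone (KHSO5, K2CO3 buffer, MeCN/dimethoxymethane, 0 °C), whose sense on E-trisubstituted alkenes corresponds to the (4R,5R) oxirane, comes back directly at 22 without a new intermediate.

Further compounds
F1 | step 13 | C6 diethylphosphonoacetate of macrocyclic epoxy alcohol 16 | COC(=O)/C1=C/CC/C(C)=C/[C@@H](OC(=O)CP(=O)(OCC)OCC)[C@H]2O[C@H]2[C@@H]1O[Si](C)(C)C(C)(C)C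
F2 | step 13 | macrocyclic α-(diethoxyphosphoryl)-γ-butyrolactone with free C8 hydroxyl (C11 epimers) | O[C@@H]1[C@H]2C(P(=O)(OCC)OCC)C(=O)O[C@@H]2/C=C(C)/CC/C=C(/C(=O)OC)[C@H]1O[Si](C)(C)C(C)(C)C
F3 | step 11 | C6 acrylate of acyclic epoxy alcohol 15 | C=CCC/C(C)=C/[C@@H](OC(=O)C=C)[C@H]1O[C@H]1[C@H](O[Si](C)(C)C(C)(C)C)C(=C)C(=O)OC
F4 | step 11 | acyclic trans-disubstituted α-methylene-γ-butyrolactone with free C8 hydroxyl carrying both metathesis alkenes | C=CCC/C(C)=C/[C@H]1OC(=O)C(=C)[C@@H]1[C@@H](O)[C@H](O[Si](C)(C)C(C)(C)C)C(=C)C(=O)OC
F0 | step 17 | none | none
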